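**Plan**

1. Retrosynthesis (labdane numbering C1–C20): remove the C15 palmitate, take the C19 acid back to an ester and the C13=C14 alkene back to a C13 methyl ketone, then cut C2–C3, C4–C5 and C9–C10 in one stroke.
2. This leaves (−)-8-phenylmenthyl methacrylate (C3, C4, C18, C19) and an open (E,E)-chain, C2 to C16, cut out of farnesylacetone and carrying a radical precursor at C2.
3. Enabling feature: the C3–C4(C18)(C19) edge of ring A is a methacrylate lying between C2 and C5; a radical at C2 is homoallylic to C5=C10, cannot cyclise and so must add to C3, and the C4 and C10 radicals that follow each find a trisubstituted E-alkene placed for 6-endo closure.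
4. Forward order: C2–C3 by addition, ring A by C4–C5, ring B by C9–C10 and the exocyclic C8=C17 by oxidative termination, all in step 6; then side-chain olefination, reduction, C15 acylation and C19 oxidation.
5. Stereochemistry: C5, C9 and C10 from chair–chair folding of the two E-alkenes, C4 from axial placement of the ester, the absolute sense from the 8-phenylmenthyl ester (wanted diastereomer purified after step 6), 13E from the olefination.

Key step: step 6

Remark: labdane numbering is used for all intermediates, (5E,9E)-farnesylacetone is taken as the commercially available, geometrically pure isomer, and the (−)-auxiliary is assumed to shield the face of the C4 radical whose blocking leads to the normal (10β-methyl) labdane series.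

**Route**

Step 1
Reactants: 1 (5E,9E)-farnesylacetone
Product: 3 (5E,9E)-13,14-epoxy-6,10,14-trimethylpentadeca-5,9-dien-2-one (racemic), via terminal bromohydrin 2 (not isolated)
Conditions: NBS (1.1 equiv), THF/H2O, 0 °C; crude bromohydrin, then K2CO3, MeOH, rt
Reagents that add atoms: water (O); N-bromosuccinimide (O=C1CCC(=O)N1Br)
Why: Electrophilic bromohydrin formation in aqueous THF is selective for the terminal, most exposed trisubstituted alkene of a coiled polyprenyl chain (water opens the bromonium ion at the tertiary carbon, so the bromine taken from N-bromosuccinimide sits at C13 of 2 only), and carbonate then closes the bromohydrin by intramolecular SN2 with loss of bromide to the epoxide, whose stereocentre is racemic and is excised in step 2.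

Step 2
Reactants: 3 (5E,9E)-13,14-epoxy-6,10,14-trimethylpentadeca-5,9-dien-2-one
Product: 5 (4E,8E)-4,8-dimethyl-12-oxotrideca-4,8-dienal, via vicinal diol 4 (not isolated)
Conditions: H5IO6, THF/H2O, 0 °C
Reagents that add atoms: water (O)
Why: In aqueous periodic acid water opens the protonated epoxide at its tertiary carbon to the vicinal diol, which is cleaved at once (Malaprade glycol cleavage) to aldehyde 5 and acetone without touching the internal alkenes or the ketone, and no stereocentre is involved.

Step 3
Reactants: 5 (4E,8E)-4,8-dimethyl-12-oxotrideca-4,8-dienal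
Product: 6 (4E,8E)-4,8-dimethyl-12-oxotrideca-4,8-dienoic acid
Conditions: NaClO2, NaH2PO4, 2-methyl-2-butene, t-BuOH/H2O, 0 °C → rt
Reagents that add atoms: sodium chlorite ([Na+].[O-]Cl=O)
Why: Pinnick oxidation converts the aldehyde into the acid chemoselectively, the alkene scavenger taking up hypochlorous acid so that the trisubstituted alkenes and the methyl ketone survive.

Step 4
Reactants: 6 (4E,8E)-4,8-dimethyl-12-oxotrideca-4,8-dienoic acid
Product: 7 1,3-dioxoisoindolin-2-yl (4E,8E)-4,8-dimethyl-12-oxotrideca-4,8-dienoate
Conditions: N-hydroxyphthalimide, DIC, DMAP (cat.), CH2Cl2, rt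
Reagents that add atoms: N-hydroxyphthalimide (O=C1N(O)C(=O)c2ccccc12)
Why: Carbodiimide (Steglich-type) esterification gives the redox-active N-acyloxyphthalimide from which the C2 radical will be released by decarboxylation, the remote ketone and alkenes being inert.

Step 5
Reactants: 8 (−)-8-phenylmenthol [(1R,2S,5R)-5-methyl-2-(2-phenylpropan-2-yl)cyclohexan-1-ol]; 9 methacryloyl chloride
Product: 10 (−)-8-phenylmenthyl methacrylate
Conditions: Et3N, DMAP (cat.), CH2Cl2, 0 °C → rt
Reagents that add atoms: none
Why: Acylation of the hindered secondary alcohol by the acid chloride under nucleophilic catalysis gives the chiral acrylate without touching the carbinol stereocentre, which is bought in.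

Step 6
Reactants: 7 1,3-dioxoisoindolin-2-yl (4E,8E)-4,8-dimethyl-12-oxotrideca-4,8-dienoate; 10 (−)-8-phenylmenthyl methacrylate
Product: 11 (−)-8-phenylmenthyl 13-oxo-14,15-dinorlabd-8(17)-en-19-oate (5α-H, 9α-H, 10β-CH3, ester carbon C19 on the β-face of C4)
Conditions: 10 (5 equiv), fac-Ir(ppy)3 (ppy = 2-phenylpyridinate, 1 mol%), Cu(O2CCH(Et)Bu)2 (5 mol%), PhCF3/MeCN, 0.02 M in 7, blue LEDs, 30 °C
Reagents that add atoms: none
Why: Proposed new method: excited fac-Ir(ppy)3 reduces the N-acyloxyphthalimide, which loses CO2 and phthalimide anion to leave the primary C2 radical; this adds to the CH2 end (C3) of 10 (C2–C3 bond), the ester-stabilised tertiary C4 radical attacks C5 (C4–C5 bond, ring A), the tertiary C10 radical attacks C9 (ring B), and the C8 radical is oxidised at divalent copper with loss of a C17 hydrogen, the tetravalent iridium turning monovalent copper over. The closest known reaction types are the decarboxylative Giese addition of redox-active esters, the oxidative free-radical polyene cyclisation of α-carbonyl radicals (trivalent manganese with divalent copper as terminating oxidant) and the photoredox/copper decarboxylative olefination, and what is new is their union in one radical chain of events. Ring A and ring B are each closed in the 6-endo-trig mode, favoured over 5-exo because the inner alkene carbons C10 and C8 are fully substituted and each closure gives a tertiary radical. C5, C10 and C9 are set by chair–chair folding of the two E-alkenes (trans ring fusion, axial C20, equatorial C9 chain), and at C4 the planar ester, smaller than methyl, should take the axial site so that C19 is β. The absolute sense is decided in the C4–C5 closure by the 8-phenylmenthyl group, whose phenyl ring lies over one face of the ester-conjugated C4 radical so that C5 should bond to the open face; the wanted diastereomer is freed from the minor ones by chromatography at this stage. The step needs addition to 10 to come before any ring closure or copper capture of the C2 radical, which the substrate secures because C2 is homoallylic to C5=C10 (only 3-exo or 4-endo closure is open to it) and which excess 10 at low copper loading supports, and it needs loss of hydrogen from C17 and not from C7 or C9, which elimination from the alkylcopper intermediate favours for the unhindered methyl group.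

Step 7
Reactants: 11 (−)-8-phenylmenthyl 13-oxo-14,15-dinorlabd-8(17)-en-19-oate; 12 triethyl phosphonoacetate
Product: 13 15-ethyl 19-[(−)-8-phenylmenthyl] (13E)-labda-8(17),13-diene-15,19-dioate
Conditions: NaH, THF, 0 °C → 60 °C
Reagents that add atoms: none
Why: Horner–Wadsworth–Emmons olefination of the unhindered methyl ketone should give mainly the E-trisubstituted enoate (the longer chain trans to the ester), the minor Z isomer being removed by chromatography, while the quaternary, non-enolisable C19 ester and the exocyclic alkene are untouched.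

Step 8
Reactants: 13 15-ethyl 19-[(−)-8-phenylmenthyl] (13E)-labda-8(17),13-diene-15,19-dioate
Product: 14 (13E)-labda-8(17),13-diene-15,19-diol (agathadiol)
Conditions: LiAlH4, THF, 0 °C, then reflux; aqueous work-up
Reagents that add atoms: none
Why: Hydride reduction takes the conjugated ethyl ester to the E-allylic alcohol by 1,2-addition and, on heating, the hindered neopentyl ester to the C19 carbinol with release of the auxiliary for recovery, and no stereocentre or alkene is affected.

Step 9
Reactants: 14 (13E)-labda-8(17),13-diene-15,19-diol; 15 palmitoyl chloride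
Product: 16 (13E)-19-hydroxylabda-8(17),13-dien-15-yl hexadecanoate
Conditions: 15 (1.05 equiv), 2,4,6-collidine, CH2Cl2, −78 → −40 °C
Reagents that add atoms: none
Why: Kinetically controlled O-acylation with one equivalent of acid chloride and a hindered pyridine base at low temperature selects the unhindered allylic C15 hydroxyl over the axial neopentyl C19 hydroxyl, which is flanked by the C20 methyl.

Step 10
Reactants: 16 (13E)-19-hydroxylabda-8(17),13-dien-15-yl hexadecanoate
Product: 17 (13E)-19-oxolabda-8(17),13-dien-15-yl hexadecanoate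
Conditions: Dess–Martin periodinane, CH2Cl2, 0 °C → rt
Reagents that add atoms: none
Why: Dess–Martin oxidation converts the neopentyl alcohol into the aldehyde, which cannot epimerise because C4 is quaternary, under conditions that spare the allylic ester and both alkenes.

Step 11
Reactants: 17 (13E)-19-oxolabda-8(17),13-dien-15-yl hexadecanoate
Product: 18 (13E)-15-(hexadecanoyloxy)labda-8(17),13-dien-19-oic acid (CNP0323052.1)
Conditions: NaClO2, NaH2PO4, 2-methyl-2-butene, t-BuOH/H2O, 0 °C → rt
Reagents that add atoms: sodium chlorite ([Na+].[O-]Cl=O)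
Why: Pinnick oxidation with an alkene scavenger turns the hindered aldehyde into the C19 acid without affecting the palmitate, the allylic system or the exocyclic alkene, and gives the target.

**Compound list**

1 | (5E,9E)-farnesylacetone [(5E,9E)-6,10,14-trimethylpentadeca-5,9,13-trien-2-one] | CC(C)=CCC/C(C)=C/CC/C(C)=C/CCC(C)=O | starting material
2 | (5E,9E)-13-bromo-14-hydroxy-6,10,14-trimethylpentadeca-5,9-dien-2-one (racemic) | CC(C)(O)C(Br)CC/C(C)=C/CC/C(C)=C/CCC(C)=O | intermediate
3 | (5E,9E)-13,14-epoxy-6,10,14-trimethylpentadeca-5,9-dien-2-one (racemic) | CC1(C)OC1CC/C(C)=C/CC/C(C)=C/CCC(C)=O | intermediate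
4 | (5E,9E)-13,14-dihydroxy-6,10,14-trimethylpentadeca-5,9-dien-2-one (racemic) | CC(C)(O)C(O)CC/C(C)=C/CC/C(C)=C/CCC(C)=O | intermediate
5 | (4E,8E)-4,8-dimethyl-12-oxotrideca-4,8-dienal | O=CCC/C(C)=C/CC/C(C)=C/CCC(C)=O | intermediate
6 | (4E,8E)-4,8-dimethyl-12-oxotrideca-4,8-dienoic acid | OC(=O)CC/C(C)=C/CC/C(C)=C/CCC(C)=O | intermediate
7 | 1,3-dioxoisoindolin-2-yl (4E,8E)-4,8-dimethyl-12-oxotrideca-4,8-dienoate | O=C(CC/C(C)=C/CC/C(C)=C/CCC(C)=O)ON1C(=O)c2ccccc2C1=O | intermediate
8 | (−)-8-phenylmenthol [(1R,2S,5R)-5-methyl-2-(2-phenylpropan-2-yl)cyclohexan-1-ol] | O[C@@H]1C[C@H](C)CC[C@H]1C(C)(C)c1ccccc1 | starting material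
9 | methacryloyl chloride | C=C(C)C(Cl)=O | starting material
10 | (−)-8-phenylmenthyl methacrylate [(1R,2S,5R)-5-methyl-2-(2-phenylpropan-2-yl)cyclohexyl 2-methylprop-2-enoate] | C=C(C)C(=O)O[C@@H]1C[C@H](C)CC[C@H]1C(C)(C)c1ccccc1 | intermediate
11 | (−)-8-phenylmenthyl 13-oxo-14,15-dinorlabd-8(17)-en-19-oate [8-phenylmenthyl (1S,4aR,5S,8aR)-1,4a-dimethyl-6-methylidene-5-(3-oxobutyl)decahydronaphthalene-1-carboxylate] | C=C1CC[C@@H]2[C@](C)(CCC[C@]2(C)C(=O)O[C@@H]3C[C@H](C)CC[C@H]3C(C)(C)c4ccccc4)[C@H]1CCC(C)=O | intermediate
12 | triethyl phosphonoacetate | CCOC(=O)CP(=O)(OCC)OCC | starting material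
13 | 15-ethyl 19-[(−)-8-phenylmenthyl] (13E)-labda-8(17),13-diene-15,19-dioate | C=C1CC[C@@H]2[C@](C)(CCC[C@]2(C)C(=O)O[C@@H]3C[C@H](C)CC[C@H]3C(C)(C)c4ccccc4)[C@H]1CC/C(C)=C/C(=O)OCC | intermediate
14 | (13E)-labda-8(17),13-diene-15,19-diol (agathadiol) | C=C1CC[C@@H]2[C@](C)(CCC[C@]2(C)CO)[C@H]1CC/C(C)=C/CO | intermediate
15 | palmitoyl chloride (hexadecanoyl chloride) | CCCCCCCCCCCCCCCC(Cl)=O | starting material
16 | (13E)-19-hydroxylabda-8(17),13-dien-15-yl hexadecanoate | C=C1CC[C@@H]2[C@](C)(CCC[C@]2(C)CO)[C@H]1CC/C(C)=C/COC(=O)CCCCCCCCCCCCCCC | intermediate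
17 | (13E)-19-oxolabda-8(17),13-dien-15-yl hexadecanoate | C=C1CC[C@@H]2[C@](C)(CCC[C@]2(C)C=O)[C@H]1CC/C(C)=C/COC(=O)CCCCCCCCCCCCCCC | intermediate
18 | (13E)-15-(hexadecanoyloxy)labda-8(17),13-dien-19-oic acid (isocupressic acid 15-palmitate, CNP0323052.1) | C=C1CC[C@@H]2[C@](C)(CCC[C@]2(C)C(=O)O)[C@H]1CC/C(C)=C/COC(=O)CCCCCCCCCCCCCCC | target

**Step count and risks**

Total step count: 11. Longest linear sequence: 10 steps (steps 1–4 and 6–11; step 5 is the side branch).

Steps most likely to fail:

1. Step 6 (proposed new method). The intermediate radicals may be intercepted before both rings are closed, by copper, by reduction or by a second molecule of the acrylate. The auxiliary may discriminate the two faces of the C4 radical only weakly or in the unwanted sense, the ester may take the equatorial site in the first closure, and the termination may remove a ring hydrogen. The fallback uses known chemistry, sets out from acid 6 and comes back at diester 13. Acid 6 is condensed with Meldrum's acid (DCC, DMAP, CH2Cl2) to the acyl Meldrum's acid F1, which is heated with alcohol 8 in toluene to the β-keto ester F2. C-Methylation (MeI, K2CO3, acetone) gives the α-methyl β-keto ester F3. Oxidative free-radical cyclisation with Mn(OAc)3·2H2O and Cu(OAc)2·H2O in AcOH, a reaction type with precedent for 8-phenylmenthyl control and for axial placement of the ester, should close rings A and B from the pre-formed C2–C3 bond and give the 3,13-diketone F4. The unhindered C13 ketone is olefinated with 12 and NaH to the 3-oxo diester F5. The C3 ketone is reduced (NaBH4, EtOH) to the 3β-alcohol F6 and converted (PhOC(S)Cl, pyridine, DMAP) into the phenyl thionocarbonate F7. Barton–McCombie deoxygenation (Bu3SnH, AIBN, toluene, 80 °C) then returns to 13.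

2. Step 7. The olefination of a methyl ketone may discriminate E from Z poorly and the geometric isomers may be hard to separate. The fallback sets out from ketone 11 and comes back at diol 14. Ketone 11 is taken through the kinetic enol phosphate F8 (LiN(i-Pr)2, THF, −78 °C, then ClP(O)(OEt)2) and eliminated with further LiN(i-Pr)2 to the terminal alkyne F9. Zirconium-catalysed methylalumination (Me3Al, Cp2ZrCl2, CH2Cl2) and trapping of the vinylalane with paraformaldehyde should give the E-allylic alcohol F10 stereospecifically, by syn addition of methyl and aluminium. LiAlH4 in THF at reflux then removes the auxiliary and meets the route at 14.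

3. Step 9. Acylation may also occur at the neopentyl C19 hydroxyl or go on to the bis-ester. The fallback sets out from diol 14 and comes back at monoester 16. The selectivity is handed to an enzyme: transesterification with vinyl palmitate catalysed by immobilised Candida antarctica lipase B (MTBE, 30 °C) should accept only the unhindered primary allylic alcohol. This fallback makes no compound outside the list (F0).

Further compounds
F1 | step 6 | 5-[(4E,8E)-1-hydroxy-4,8-dimethyl-12-oxotrideca-4,8-dien-1-ylidene]-2,2-dimethyl-1,3-dioxane-4,6-dione (acyl Meldrum's acid, enol form) | CC1(C)OC(=O)C(=C(O)CC/C(C)=C/CC/C(C)=C/CCC(C)=O)C(=O)O1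
F2 | step 6 | (−)-8-phenylmenthyl (6E,10E)-6,10-dimethyl-3,14-dioxopentadeca-6,10-dienoate | O=C(CC(=O)CC/C(C)=C/CC/C(C)=C/CCC(C)=O)O[C@@H]1C[C@H](C)CC[C@H]1C(C)(C)c1ccccc1
F3 | step 6 | (−)-8-phenylmenthyl (6E,10E)-2,6,10-trimethyl-3,14-dioxopentadeca-6,10-dienoate (C2 epimers) | CC(C(=O)CC/C(C)=C/CC/C(C)=C/CCC(C)=O)C(=O)O[C@@H]1C[C@H](C)CC[C@H]1C(C)(C)c1ccccc1
F4 | step 6 | (−)-8-phenylmenthyl 3,13-dioxo-14,15-dinorlabd-8(17)-en-19-oate | C=C1CC[C@@H]2[C@](C)(CCC(=O)[C@]2(C)C(=O)O[C@@H]3C[C@H](C)CC[C@H]3C(C)(C)c4ccccc4)[C@H]1CCC(C)=O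
F5 | step 6 | 15-ethyl 19-[(−)-8-phenylmenthyl] (13E)-3-oxolabda-8(17),13-diene-15,19-dioate | C=C1CC[C@@H]2[C@](C)(CCC(=O)[C@]2(C)C(=O)O[C@@H]3C[C@H](C)CC[C@H]3C(C)(C)c4ccccc4)[C@H]1CC/C(C)=C/C(=O)OCC
F6 | step 6 | 15-ethyl 19-[(−)-8-phenylmenthyl] (13E)-3β-hydroxylabda-8(17),13-diene-15,19-dioate | C=C1CC[C@@H]2[C@](C)(CC[C@H](O)[C@]2(C)C(=O)O[C@@H]3C[C@H](C)CC[C@H]3C(C)(C)c4ccccc4)[C@H]1CC/C(C)=C/C(=O)OCC
F7 | step 6 | 15-ethyl 19-[(−)-8-phenylmenthyl] (13E)-3β-(phenoxycarbonothioyloxy)labda-8(17),13-diene-15,19-dioate | C=C1CC[C@@H]2[C@](C)(CC[C@H](OC(=S)Oc5ccccc5)[C@]2(C)C(=O)O[C@@H]3C[C@H](C)CC[C@H]3C(C)(C)c4ccccc4)[C@H]1CC/C(C)=C/C(=O)OCC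
F8 | step 7 | (−)-8-phenylmenthyl 13-(diethoxyphosphoryloxy)-14,15-dinorlabda-8(17),13(16)-dien-19-oate | C=C1CC[C@@H]2[C@](C)(CCC[C@]2(C)C(=O)O[C@@H]3C[C@H](C)CC[C@H]3C(C)(C)c4ccccc4)[C@H]1CCC(=C)OP(=O)(OCC)OCC
F9 | step 7 | (−)-8-phenylmenthyl (1S,4aR,5S,8aR)-5-(but-3-yn-1-yl)-1,4a-dimethyl-6-methylidenedecahydronaphthalene-1-carboxylate | C=C1CC[C@@H]2[C@](C)(CCC[C@]2(C)C(=O)O[C@@H]3C[C@H](C)CC[C@H]3C(C)(C)c4ccccc4)[C@H]1CCC#C
F10 | step 7 | (−)-8-phenylmenthyl (13E)-15-hydroxylabda-8(17),13-dien-19-oate | C=C1CC[C@@H]2[C@](C)(CCC[C@]2(C)C(=O)O[C@@H]3C[C@H](C)CC[C@H]3C(C)(C)c4ccccc4)[C@H]1CC/C(C)=C/CO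
F0 | step 9 | none | none
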